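**Retrosynthetic overview**
1. Ring C is opened at O1–C2: the flavone should come from an ortho-hydroxyaryl ynone by 6-endo oxa-Michael closure, and the ynone carbonyl (C4) is carried as a dioxolane until ring A exists.
2. Ring A is taken apart at C5–C6, C4a–C8a and C8–C8a (Dötz benzannulation): a methoxy(1-methoxyvinyl)carbene chromium complex supplies C6, C7, C8 and, from one CO ligand, C8a with O1; the terminal alkyne of a diynyl ketal supplies C5 and C4a.
3. Feature used: in ring A the O1-bearing C8a lies para to the methoxy carbon C6 and ortho to C4a, which carries C4. This is a 4-methoxyphenol with an ortho carbon substituent, the pattern that the benzannulation delivers.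
4. The diynyl ketal comes from 3,4,5-trimethoxyphenylacetylene and 3-(trimethylsilyl)propynal; the carbene complex comes from methyl vinyl ether and Cr(CO)6.
5. Ring order: ring B purchased, ring A formed in step 6, ring C closed in step 8.

Key step: step 6

Remark: the target has no stereocentre. The carbinol carbon made in step 2 is formed racemic and is removed in step 3. The four starting materials are taken as purchased.

**Step 1**
Reactants: 1 methyl vinyl ether; 2 chromium hexacarbonyl, Cr(CO)6
Product: 5 pentacarbonyl[methoxy(1-methoxyvinyl)carbene]chromium, via 1-methoxyvinyllithium 3 (not isolated), via lithium acylchromate 4 (not isolated)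
Conditions: t-BuLi, THF, −78 → 0 °C; Cr(CO)6, THF, −78 °C → rt; solvent exchange; Me3OBF4, CH2Cl2, 0 °C; cold chromatography under Ar
Reagents that add atoms: trimethyloxonium tetrafluoroborate, C[O+](C)C.F[B-](F)(F)F
Why: Fischer carbene synthesis, in which the α-lithiated enol ether adds to a CO ligand of Cr(CO)6 and the hard oxonium salt methylates the acylate oxygen under anhydrous conditions that spare the enol ether; α-alkoxyalkenyllithium reagents from cyclic enol ethers are converted to isolable chromium carbene complexes in the same way.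

**Step 2**
Reactants: 6 5-ethynyl-1,2,3-trimethoxybenzene; 7 3-(trimethylsilyl)prop-2-ynal
Product: 9 racemic 1-(3,4,5-trimethoxyphenyl)-5-(trimethylsilyl)penta-1,4-diyn-3-ol, via lithium arylacetylide 8 (not isolated)
Conditions: n-BuLi, THF, −78 °C; then 7, −78 → 0 °C; aq. NH4Cl
Reagents that add atoms: none
Why: 1,2-addition of a lithium acetylide to an aldehyde; the carbinol stereocentre forms without control (racemic) and is removed in step 3.

**Step 3**
Reactants: 9 racemic 1-(3,4,5-trimethoxyphenyl)-5-(trimethylsilyl)penta-1,4-diyn-3-ol
Product: 10 1-(3,4,5-trimethoxyphenyl)-5-(trimethylsilyl)penta-1,4-diyn-3-one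
Conditions: activated MnO2, CH2Cl2, rt
Reagents that add atoms: none
Why: MnO2 oxidation of a doubly propargylic alcohol under neutral heterogeneous conditions, which spare the alkynylsilane and expose the cross-conjugated diynone to neither base nor nucleophile.

**Step 4**
Reactants: 10 1-(3,4,5-trimethoxyphenyl)-5-(trimethylsilyl)penta-1,4-diyn-3-one
Product: 11 trimethyl({2-[(3,4,5-trimethoxyphenyl)ethynyl]-1,3-dioxolan-2-yl}ethynyl)silane
Conditions: Me3SiOCH2CH2OSiMe3, Me3SiOSO2CF3 (cat.), CH2Cl2, −78 → −20 °C; pyridine quench
Reagents that add atoms: 1,2-bis(trimethylsilyloxy)ethane, C[Si](C)(C)OCCO[Si](C)(C)C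
Why: Noyori ketalization, in which the silyl triflate activates the carbonyl and the bis-silyl ether delivers both oxygens at low temperature without free glycol or protic acid, so that conjugate addition to the diynone is held back and formation of hexamethyldisiloxane drives the exchange.

**Step 5**
Reactants: 11 trimethyl({2-[(3,4,5-trimethoxyphenyl)ethynyl]-1,3-dioxolan-2-yl}ethynyl)silane
Product: 12 2-ethynyl-2-[(3,4,5-trimethoxyphenyl)ethynyl]-1,3-dioxolane
Conditions: K2CO3 (cat.), MeOH, 0 °C → rt
Reagents that add atoms: none
Why: protodesilylation of the alkynylsilane by catalytic methoxide, to which the ketal, the aryl ethers and the internal alkyne are inert.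

**Step 6**
Reactants: 5 pentacarbonyl[methoxy(1-methoxyvinyl)carbene]chromium; 12 2-ethynyl-2-[(3,4,5-trimethoxyphenyl)ethynyl]-1,3-dioxolane
Product: 14 4,5-dimethoxy-2-{2-[(3,4,5-trimethoxyphenyl)ethynyl]-1,3-dioxolan-2-yl}phenol, via tricarbonylchromium arene complex 13 (not isolated)
Conditions: 5 (1.3 equiv), THF (0.05 M), 50 °C, Ar; then air, daylight, Et2O, rt; Et3N-deactivated silica
Reagents that add atoms: none
Why: Dötz benzannulation: thermal loss of one CO from 5 opens a site for the terminal alkyne of 12, which inserts into the Cr=C bond with its CH carbon joined to the former carbene carbon (C5–C6), a CO ligand then inserts to give a chromium-bound dienylketene (C4a–C8a), and 6π-electrocyclization of the ketene onto the CH2 terminus of the methoxyvinyl unit (C8–C8a) followed by enolization gives the phenol as its tricarbonylchromium complex 13, which air and light should convert to 14. The closest known reaction type is the benzannulation of alkenyl(methoxy)carbene pentacarbonylchromium complexes with terminal alkynes, including complexes with an oxygen substituent on the alkenyl α-carbon. Ring A is closed by a formal [3+2+1] assembly whose ring-closing event is the 6π-electrocyclization of the dienylketene to a six-membered carbocycle, and no stereocentre is formed. Two selectivities are needed: the alkyne substituent must end ortho to the new hydroxyl, which the size difference between the quaternary ketal carbon and hydrogen secures during insertion, and only the terminal alkyne may react, which the aryl cap and the adjacent quaternary carbon secure by hindering the internal triple bond, while the one-atom spacer between the two alkynes rules out an intramolecular second insertion. The dioxolane keeps the ynone carbonyl out of the reaction, and decomplexation by air instead of a strong oxidant such as (NH4)2Ce(NO3)6 avoids oxidation of the para-methoxyphenol to a quinone.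

**Step 7**
Reactants: 14 4,5-dimethoxy-2-{2-[(3,4,5-trimethoxyphenyl)ethynyl]-1,3-dioxolan-2-yl}phenol
Product: 15 1-(2-hydroxy-4,5-dimethoxyphenyl)-3-(3,4,5-trimethoxyphenyl)prop-2-yn-1-one
Conditions: 1 M aq. HCl, THF, rt
Reagents that add atoms: water, O
Why: acid-catalysed ketal hydrolysis, made easy because the oxocarbenium ion at C4 is stabilised by the ortho hydroxyl and the para C7 methoxy group of the new ring A, so that dilute acid at room temperature should release the hydrogen-bonded ynone without any base that could trigger 5-exo closure.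

**Step 8**
Reactants: 15 1-(2-hydroxy-4,5-dimethoxyphenyl)-3-(3,4,5-trimethoxyphenyl)prop-2-yn-1-one
Product: 16 Prosogerin C, 6,7-dimethoxy-2-(3,4,5-trimethoxyphenyl)-4H-chromen-4-one
Conditions: K2CO3, acetone, reflux
Reagents that add atoms: none
Why: intramolecular oxa-Michael addition of the phenoxide to the ynone β-carbon C2 (6-endo-dig), the mode that K2CO3 in aprotic acetone favours for ortho-hydroxyaryl arylethynyl ketones over 5-exo closure to the aurone, followed by protonation at C3.

**Compound list**
1 | methyl vinyl ether | COC=C | starting material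
2 | chromium hexacarbonyl, Cr(CO)6 | O=C=[Cr](=C=O)(=C=O)(=C=O)(=C=O)=C=O | starting material
3 | 1-methoxyvinyllithium (formed in the flask) | [Li]C(=C)OC | intermediate
4 | lithium pentacarbonyl(2-methoxyacryloyl)chromate (formed in the flask) | [Li+].COC(=C)C([O-])=[Cr](=C=O)(=C=O)(=C=O)(=C=O)=C=O | intermediate
5 | pentacarbonyl[methoxy(1-methoxyvinyl)carbene]chromium | COC(=C)C(OC)=[Cr](=C=O)(=C=O)(=C=O)(=C=O)=C=O | intermediate
6 | 5-ethynyl-1,2,3-trimethoxybenzene | C#Cc1cc(OC)c(OC)c(OC)c1 | starting material
7 | 3-(trimethylsilyl)prop-2-ynal | C[Si](C)(C)C#CC=O | starting material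
8 | lithium (3,4,5-trimethoxyphenyl)acetylide (formed in the flask) | [Li]C#Cc1cc(OC)c(OC)c(OC)c1 | intermediate
9 | racemic 1-(3,4,5-trimethoxyphenyl)-5-(trimethylsilyl)penta-1,4-diyn-3-ol | COc1cc(C#CC(O)C#C[Si](C)(C)C)cc(OC)c1OC | intermediate
10 | 1-(3,4,5-trimethoxyphenyl)-5-(trimethylsilyl)penta-1,4-diyn-3-one | COc1cc(C#CC(=O)C#C[Si](C)(C)C)cc(OC)c1OC | intermediate
11 | trimethyl({2-[(3,4,5-trimethoxyphenyl)ethynyl]-1,3-dioxolan-2-yl}ethynyl)silane | COc1cc(C#CC2(C#C[Si](C)(C)C)OCCO2)cc(OC)c1OC | intermediate
12 | 2-ethynyl-2-[(3,4,5-trimethoxyphenyl)ethynyl]-1,3-dioxolane | C#CC1(C#Cc2cc(OC)c(OC)c(OC)c2)OCCO1 | intermediate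
13 | tricarbonylchromium complex of phenol 14, chromium bound hexahapto to ring A (formed in the flask) | COc1cc(O)c(C2(C#Cc3cc(OC)c(OC)c(OC)c3)OCCO2)cc1OC.[Cr](=C=O)(=C=O)=C=O | intermediate
14 | 4,5-dimethoxy-2-{2-[(3,4,5-trimethoxyphenyl)ethynyl]-1,3-dioxolan-2-yl}phenol | COc1cc(O)c(C2(C#Cc3cc(OC)c(OC)c(OC)c3)OCCO2)cc1OC | intermediate
15 | 1-(2-hydroxy-4,5-dimethoxyphenyl)-3-(3,4,5-trimethoxyphenyl)prop-2-yn-1-one | COc1cc(O)c(C(=O)C#Cc2cc(OC)c(OC)c(OC)c2)cc1OC | intermediate
16 | Prosogerin C, 6,7-dimethoxy-2-(3,4,5-trimethoxyphenyl)-4H-chromen-4-one | COc1cc2oc(-c3cc(OC)c(OC)c(OC)c3)cc(=O)c2cc1OC | target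

**Step count**
Total: 8 steps. Longest linear sequence: 7 steps (steps 2 to 8, from 6 and 7); the carbene complex is a one-step side branch.

**Steps most likely to fail**

1. Step 6. The electron-rich carbene complex with its unsubstituted vinyl terminus may decompose or oligomerise on heating before it loses CO and captures the alkyne. The terminal alkyne may also insert more than once, and the free para-methoxyphenol may be oxidised during decomplexation. The doubt about the lifetime of 5 on isolation in step 1 is counted here. Fallback: it sets out from arylacetylene 6 and comes back at 16, and makes ring C and the C4 carbonyl by palladium catalysis instead of building ring A. Purchased 3,4-dimethoxyphenol F1 is iodinated with N-iodosuccinimide (MeCN, 0 °C) ortho to the hydroxyl and para to the 3-methoxy group to give 2-iodo-4,5-dimethoxyphenol F2. Carbonylative Sonogashira-type coupling of F2 with 6 (PdCl2(dppf) cat., CO, Et2NH, 120 °C) should form ynone 15 in the flask. Diethylamine adds to it to give the diethylaminoenone F3 (not isolated), which closes by addition–elimination to flavone 16.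

2. Step 4. The silylated glycol may add in conjugate fashion to the doubly activated triple bonds instead of at the carbonyl carbon, or the exchange may stall because the dialkynyl oxocarbenium ion is poorly stabilised. Fallback: it sets out from diynol 9 and comes back at ynone 15, and masks the ynone one oxidation level lower instead of as a ketal. The carbinol is silylated (t-BuMe2SiCl, imidazole, DMF) to the racemic silyl ether F4, and the alkynylsilane is cleaved (K2CO3, MeOH, 0 °C) to the terminal diyne F5. F5 is benzannulated with carbene complex 5 under the conditions of step 6 to give, through the tricarbonylchromium complex F6 (not isolated), the silyloxy phenol F7. Bu4NF (THF, 0 °C) frees the diol F8, and activated MnO2 (CH2Cl2, rt) oxidises the benzylic, propargylic carbinol to 15.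

3. Step 8. The phenoxide may close 5-exo-dig onto the α-carbon in competition with the 6-endo mode, which would divert material to the aurone skeleton. Fallback: it sets out from 15 and comes back at 16. Pyrrolidine (EtOH, rt) adds to the ynone to give the pyrrolidinyl enaminone F9, in which C2 is an sp2 carbon carrying a leaving group. The phenol can then only close the six-membered ring by addition–elimination (AcOH, EtOH, reflux) with loss of pyrrolidine.

**Further compounds**
F1 | step 6 | 3,4-dimethoxyphenol (purchased) | COc1ccc(O)cc1OC
F2 | step 6 | 2-iodo-4,5-dimethoxyphenol | COc1cc(O)c(I)cc1OC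
F3 | step 6 | (E)-3-(diethylamino)-1-(2-hydroxy-4,5-dimethoxyphenyl)-3-(3,4,5-trimethoxyphenyl)prop-2-en-1-one (not isolated) | CCN(CC)/C(=C/C(=O)c1cc(OC)c(OC)cc1O)c1cc(OC)c(OC)c(OC)c1
F4 | step 4 | racemic tert-butyl(dimethyl){[1-(3,4,5-trimethoxyphenyl)-5-(trimethylsilyl)penta-1,4-diyn-3-yl]oxy}silane | COc1cc(C#CC(O[Si](C)(C)C(C)(C)C)C#C[Si](C)(C)C)cc(OC)c1OC
F5 | step 4 | racemic tert-butyl(dimethyl){[1-(3,4,5-trimethoxyphenyl)penta-1,4-diyn-3-yl]oxy}silane | C#CC(O[Si](C)(C)C(C)(C)C)C#Cc1cc(OC)c(OC)c(OC)c1
F6 | step 4 | tricarbonylchromium complex of F7, chromium bound hexahapto to ring A (not isolated) | COc1cc(O)c(C(O[Si](C)(C)C(C)(C)C)C#Cc2cc(OC)c(OC)c(OC)c2)cc1OC.[Cr](=C=O)(=C=O)=C=O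
F7 | step 4 | racemic 2-{1-[(tert-butyldimethylsilyl)oxy]-3-(3,4,5-trimethoxyphenyl)prop-2-yn-1-yl}-4,5-dimethoxyphenol | COc1cc(O)c(C(O[Si](C)(C)C(C)(C)C)C#Cc2cc(OC)c(OC)c(OC)c2)cc1OC
F8 | step 4 | racemic 2-[1-hydroxy-3-(3,4,5-trimethoxyphenyl)prop-2-yn-1-yl]-4,5-dimethoxyphenol | COc1cc(O)c(C(O)C#Cc2cc(OC)c(OC)c(OC)c2)cc1OC
F9 | step 8 | (E)-1-(2-hydroxy-4,5-dimethoxyphenyl)-3-(pyrrolidin-1-yl)-3-(3,4,5-trimethoxyphenyl)prop-2-en-1-one | O=C(/C=C(/N1CCCC1)c1cc(OC)c(OC)c(OC)c1)c1cc(OC)c(OC)cc1O
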